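**Retrosynthetic overview**

1. Numbering follows the nonadec-1-ene chain: C10 = ester carbinol, C11 and C14 = ring carbons on the ring oxygen, C13 = ring carbinol; the target is (10R,11R,13S,14S). The only ring (oxolane) is closed last, through the C14–O bond, by invertive 5-exo displacement of a C14 chloride by the C11 hydroxyl.
2. C11 carbinol ⇐ C11 ketone, by 1,3-syn reduction directed by the C13 hydroxyl.
3. C12–C13 bond ⇐ anti-selective boron aldol between an α-chloroaldehyde (C13–C19) and the methyl side of an α-stearoyloxy methyl ketone (C1–C12).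
4. C10–O ester bond and C10 stereocentre ⇐ amine-catalysed asymmetric α-acyloxylation of an achiral methyl ketone with a diacyl peroxide (new reaction); C14–Cl stereocentre ⇐ organocatalytic α-chlorination of an achiral aldehyde.
5. Achiral inputs: a C11 ω-alkenoic acid, a C18 acyl chloride (two molecules per peroxide) and a C7 aldehyde.

**Route**

Step 1
Reactants: 1 undec-10-enoic acid
Product: 4 dodec-11-en-2-one, via lithium undec-10-enoate 2 (not isolated), via dilithium gem-diolate 3 (not isolated)
Conditions: MeLi (2.2 equiv), Et2O, 0 °C to rt; poured into cold 1 M HCl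
Reagents that add atoms: methyllithium, [Li]C
Why: A second methyllithium adds to the lithium carboxylate to give a dilithium gem-diolate that cannot over-add and collapses to the methyl ketone only on acidic quench (organolithium methyl ketone synthesis from a carboxylic acid), and no stereocentre is formed.

Step 2
Reactants: 5 octadecanoyl chloride (2.0 equiv; two molecules are joined through one peroxide bridge)
Product: 7 dioctadecanoyl peroxide, via octadecaneperoxoic acid 6 (not isolated)
Conditions: 5 (2.0 equiv), 30% aq H2O2 (1.1 equiv), NaOH (2.2 equiv), THF/hexane–H2O, 0 °C; solid filtered, washed with water and dried below 30 °C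
Reagents that add atoms: hydrogen peroxide, OO; octadecanoyl chloride (the second equivalent of 5), CCCCCCCCCCCCCCCCCC(=O)Cl
Why: Hydroperoxide anion is an alpha-effect nucleophile that is acylated by the first molecule of 5 to the peracid anion, which is acylated by the second molecule of 5 faster than the acyl chloride hydrolyses (Schotten–Baumann-type peracylation), giving the symmetrical diacyl peroxide with no stereocentre.

Step 3
Reactants: 4 dodec-11-en-2-one (2.0 equiv); 7 dioctadecanoyl peroxide (1.0 equiv)
Product: 8 (3R)-2-oxododec-11-en-3-yl octadecanoate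
Conditions: 9-amino(9-deoxy)-epi-quinine or 9-amino(9-deoxy)-epi-quinidine (10 mol%, the pseudoenantiomer that gives (R)-8), Cl3CCO2H (20 mol%), 2,6-di-tert-butyl-4-methylphenol (10 mol%), THF, 30 °C, 48 h
Reagents that add atoms: none
Why: Proposed new method: the chiral primary amine condenses with 4 to the more substituted enamine, whose C3 carbon attacks the weak O–O bond of the peroxide (or, after N-acyloxylation of the amine, the N-acyloxy enamine undergoes a [3,3]-sigmatropic shift) inside the ion pair held by the protonated quinuclidine, so the stearoyloxy group is delivered to one enamine face and sets C10 as R before hydrolysis releases 8 and the amine; the closest known reactions are the cinchona-primary-amine-catalysed α-benzoyloxylation of cyclic ketones with dibenzoyl peroxide and the stoichiometric α-acyloxylation of unsymmetrical ketones at the more substituted carbon with N-alkyl-O-acylhydroxylamines, neither shown for an acyclic methyl alkyl ketone or an aliphatic diacyl peroxide, and the facial sense must be confirmed on the first run, which settles the choice between the pseudoenantiomeric amines.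

Step 4
Reactants: 9 heptanal
Product: 10 (2R)-2-chloroheptanal
Conditions: N-chlorosuccinimide (1.2 equiv), (2S,5S)-2,5-diphenylpyrrolidine (10 mol%), CH2Cl2, 0 °C to rt; pentane, filtered, used crude at once
Reagents that add atoms: N-chlorosuccinimide, ClN1C(=O)CCC1=O
Why: The C2-symmetric pyrrolidine forms an E-enamine with one face shielded by the neighbouring phenyl group, so chlorine is delivered to the open face and sets C14 as R (enamine-catalysed asymmetric α-chlorination of an aldehyde).

Step 5
Reactants: 8 (3R)-2-oxododec-11-en-3-yl octadecanoate; 10 (2R)-2-chloroheptanal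
Product: 13 (10R,13S,14R)-14-chloro-13-hydroxy-11-oxononadec-1-en-10-yl octadecanoate, via dicyclohexylboron enolate 11 (not isolated), via dicyclohexylboron aldolate 12 (not isolated)
Conditions: 8, (c-C6H11)2BCl (1.3 equiv), Et3N (1.2 equiv), Et2O, −78 to 0 °C, 1 h; 10 (1.3 equiv), −78 °C, 3 h, then −20 °C; MeOH, pH 7 buffer, 30% H2O2, 0 °C
Reagents that add atoms: none
Why: Kinetic enolisation with the chloroborane occurs at the methyl group and the non-basic boron enolate adds to the α-chloroaldehyde with the C–Cl and C=O dipoles opposed (Cornforth model), giving the 13,14-anti chlorohydrin and so setting C13 as S (boron aldol reaction) without touching the stearate or the C10 and C14 centres.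

Step 6
Reactants: 13 (10R,13S,14R)-14-chloro-13-hydroxy-11-oxononadec-1-en-10-yl octadecanoate
Product: 15 (10R,11R,13S,14R)-14-chloro-11,13-dihydroxynonadec-1-en-10-yl octadecanoate, via diethylboron chelate 14 (not isolated)
Conditions: Et2BOMe (1.2 equiv), THF/MeOH 4:1, −78 °C, 20 min; NaBH4 (1.2 equiv), −78 °C, 3 h; AcOH, then MeOH co-evaporation
Reagents that add atoms: none
Why: The diethylboryl group ties the C13 oxygen to the C11 carbonyl in a six-membered chelate and external hydride adds axially, giving the 11,13-syn diol and so setting C11 as R (Narasaka–Prasad reduction) at a temperature at which ester, chloride and alkene are inert.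

Step 7
Reactants: 15 (10R,11R,13S,14R)-14-chloro-11,13-dihydroxynonadec-1-en-10-yl octadecanoate
Product: 16 (1R)-1-[(2R,4S,5S)-4-hydroxy-5-pentyloxolan-2-yl]dec-9-en-1-yl octadecanoate
Conditions: AgOTf (1.5 equiv), Ag2O (1.5 equiv), THF, 20 to 50 °C, dark
Reagents that add atoms: none
Why: Silver-assisted departure of chloride lets the C11 hydroxyl close the oxolane by 5-exo-tet SN2 displacement with inversion at C14 (R to S), placing the pentyl group cis to the C13 hydroxyl and trans to the side chain (intramolecular Williamson-type etherification of a chlorodiol), while Ag2O takes up the acid so that ester and alkene survive.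

**Compound list**

1 | undec-10-enoic acid | OC(=O)CCCCCCCCC=C | starting material
2 | lithium undec-10-enoate | [Li+].[O-]C(=O)CCCCCCCCC=C | intermediate
3 | dilithium dodec-11-ene-2,2-bis(olate) | [Li+].[Li+].CC([O-])([O-])CCCCCCCCC=C | intermediate
4 | dodec-11-en-2-one | CC(=O)CCCCCCCCC=C | intermediate
5 | octadecanoyl chloride | CCCCCCCCCCCCCCCCCC(=O)Cl | starting material
6 | octadecaneperoxoic acid (present as its sodium salt in the alkaline mixture) | CCCCCCCCCCCCCCCCCC(=O)OO | intermediate
7 | dioctadecanoyl peroxide | CCCCCCCCCCCCCCCCCC(=O)OOC(=O)CCCCCCCCCCCCCCCCC | intermediate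
8 | (3R)-2-oxododec-11-en-3-yl octadecanoate | CC(=O)[C@H](OC(=O)CCCCCCCCCCCCCCCCC)CCCCCCCC=C | intermediate
9 | heptanal | CCCCCCC=O | starting material
10 | (2R)-2-chloroheptanal | O=C[C@H](Cl)CCCCC | intermediate
11 | (3R)-2-[(dicyclohexylboranyl)oxy]dodeca-1,11-dien-3-yl octadecanoate | C=C(OB(C1CCCCC1)C1CCCCC1)[C@H](OC(=O)CCCCCCCCCCCCCCCCC)CCCCCCCC=C | intermediate
12 | (10R,13S,14R)-14-chloro-13-[(dicyclohexylboranyl)oxy]-11-oxononadec-1-en-10-yl octadecanoate | C=CCCCCCCC[C@@H](OC(=O)CCCCCCCCCCCCCCCCC)C(=O)C[C@H](OB(C1CCCCC1)C1CCCCC1)[C@H](Cl)CCCCC | intermediate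
13 | (10R,13S,14R)-14-chloro-13-hydroxy-11-oxononadec-1-en-10-yl octadecanoate | C=CCCCCCCC[C@@H](OC(=O)CCCCCCCCCCCCCCCCC)C(=O)C[C@H](O)[C@H](Cl)CCCCC | intermediate
14 | (10R,13S,14R)-14-chloro-13-[(diethylboranyl)oxy]-11-oxononadec-1-en-10-yl octadecanoate | C=CCCCCCCC[C@@H](OC(=O)CCCCCCCCCCCCCCCCC)C(=O)C[C@H](OB(CC)CC)[C@H](Cl)CCCCC | intermediate
15 | (10R,11R,13S,14R)-14-chloro-11,13-dihydroxynonadec-1-en-10-yl octadecanoate | C=CCCCCCCC[C@@H](OC(=O)CCCCCCCCCCCCCCCCC)[C@H](O)C[C@H](O)[C@H](Cl)CCCCC | intermediate
16 | (1R)-1-[(2R,4S,5S)-4-hydroxy-5-pentyloxolan-2-yl]dec-9-en-1-yl octadecanoate | C=CCCCCCCC[C@@H](OC(=O)CCCCCCCCCCCCCCCCC)[C@H]1C[C@H](O)[C@H](CCCCC)O1 | target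

**Count and risks**

Total step count: 7 (steps 1 and 2 are one-step preparations of the ketone and the peroxide). Longest linear sequence: 5 (steps 1, 3, 5, 6, 7).

The three steps most likely to fail:

Step 3 (the new reaction). It can fail through attack at the methyl carbon instead of C3, through low enantioselectivity, or through oxidation of the amine by the peroxide. The fallback uses known chemistry, sets out from 4 and comes back at 8. L-Proline-catalysed α-aminoxylation of 4 with nitrosobenzene (L-proline 30 mol%, slow addition of PhNO, DMSO, rt) takes methyl alkyl ketones at the internal carbon and gives (3R)-3-[(phenylamino)oxy]dodec-11-en-2-one F1. CuSO4·5H2O (30 mol%) in MeOH at 0 °C cleaves the N–O bond to (3R)-3-hydroxydodec-11-en-2-one F2. Acylation with 5 (pyridine, 4-(dimethylamino)pyridine 5 mol%, CH2Cl2, 0 °C) returns 8.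

Step 5. The C10 stereocentre of the enolate may oppose the Cornforth preference of the aldehyde, residual amine may epimerise 10, and enolisation may stray to the C10 side. The fallback sets out from 8 and comes back at 13. Soft silylation (TMSOTf, Et3N, CH2Cl2, −78 to 0 °C; the internal enol ether would be tetrasubstituted and is disfavoured) gives (3R)-2-[(trimethylsilyl)oxy]dodeca-1,11-dien-3-yl octadecanoate F3. A Mukaiyama aldol with 10 (BF3·OEt2, CH2Cl2, −78 °C) then runs through an open transition state under polar Felkin–Anh control, again 13,14-anti and with no amine present, and gives 13 after aqueous work-up.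

Step 6. The chelate-controlled 11,13-syn delivery may not be selective enough; the vicinal hydroxy ester can also shift its acyl group from O10 to O11. The fallback replaces substrate control by catalyst control, sets out from 13 and comes back at 15. Silylation (Et3SiCl, imidazole, DMF, 0 °C) gives (10R,13S,14R)-14-chloro-11-oxo-13-[(triethylsilyl)oxy]nonadec-1-en-10-yl octadecanoate F4. Corey–Bakshi–Shibata reduction with (S)-1-methyl-3,3-diphenyltetrahydro-1H,3H-pyrrolo[1,2-c][1,3,2]oxazaborole (30 mol%) and catecholborane in toluene at −78 °C treats the branched C10 side as the large group and gives (10R,11R,13S,14R)-14-chloro-11-hydroxy-13-[(triethylsilyl)oxy]nonadec-1-en-10-yl octadecanoate F5; catecholborane leaves the terminal alkene alone. HF·pyridine in THF at 0 °C removes the silyl group and returns 15.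

**Further compounds**

F1 | step 3 | (3R)-3-[(phenylamino)oxy]dodec-11-en-2-one | CC(=O)[C@H](ONc1ccccc1)CCCCCCCC=C
F2 | step 3 | (3R)-3-hydroxydodec-11-en-2-one | CC(=O)[C@H](O)CCCCCCCC=C
F3 | step 5 | (3R)-2-[(trimethylsilyl)oxy]dodeca-1,11-dien-3-yl octadecanoate | C=C(O[Si](C)(C)C)[C@H](OC(=O)CCCCCCCCCCCCCCCCC)CCCCCCCC=C
F4 | step 6 | (10R,13S,14R)-14-chloro-11-oxo-13-[(triethylsilyl)oxy]nonadec-1-en-10-yl octadecanoate | C=CCCCCCCC[C@@H](OC(=O)CCCCCCCCCCCCCCCCC)C(=O)C[C@H](O[Si](CC)(CC)CC)[C@H](Cl)CCCCC
F5 | step 6 | (10R,11R,13S,14R)-14-chloro-11-hydroxy-13-[(triethylsilyl)oxy]nonadec-1-en-10-yl octadecanoate | C=CCCCCCCC[C@@H](OC(=O)CCCCCCCCCCCCCCCCC)[C@H](O)C[C@H](O[Si](CC)(CC)CC)[C@H](Cl)CCCCC
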